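**Assumption:** the target is read as (1S,2R)-1-[(1S,2E)-1-hydroxy-3-(4-hydroxyphenyl)prop-2-en-1-yl]-6,7-dimethoxy-1,2,3,4-tetrahydronaphthalen-2-ol (cis-1,2; heptanoid numbering C-1 to C-7 from dimethoxyphenyl ring A to hydroxyphenyl ring B, i.e. 3R,4S,5S), and its biogenesis is taken to be the Friedel–Crafts closure of an epoxidised linear 1,7-diarylheptanoid (ring A carbon onto C-4).

## Retrosynthetic overview

1. Target ⇒ aryl-alkynyl diol: the (E)-styrene and the phenol are unmasked last from a C-6/C-7 alkyne, which keeps C-5 from ionising during ring closure.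
2. Key disconnection, ring A–C-4 bond ⇒ linear diarylheptanoid cis-3,4-epoxide with a free C-5 carbinol. A biomimetic 6-endo epoxide–arene Friedel–Crafts closure is the only ring-forming C–C bond formation and turns the cis-epoxide into the cis-1,2-tetralin by inversion at C-4.
3. C-5–C-6 bond ⇒ cis-epoxy aldehyde + aryl acetylide (Felkin–Anh addition sets C-5).
4. Epoxy aldehyde ⇒ cis-vinyl epoxide (ozonolysis) ⇒ 3-(3,4-dimethoxyphenyl)propanal + allyl chloride (asymmetric (Z)-γ-chloroallylboration sets C-3 and C-4).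
5. Ring order: oxirane (step 1), then the carbocyclic ring of the tetralin (step 4); both benzene rings are bought intact.

## Route

**Step 1**
Reactants: 1 3-(3,4-dimethoxyphenyl)propanal; 2 allyl chloride (3-chloroprop-1-ene)
Product: 4 (2R,3S)-2-[2-(3,4-dimethoxyphenyl)ethyl]-3-ethenyloxirane (cis-vinyl epoxide), via syn-chlorohydrin 3 (not isolated)
Conditions: 2, (−)-Ipc2BOMe [(−)-B-methoxydiisopinocampheylborane], LiN(c-C6H11)2 [from HN(c-C6H11)2, n-BuLi], Et2O, −95 °C; BF3·OEt2; 1, −95 °C; then NaOH, H2O2, 0 °C → rt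
Reagents that add atoms: none
Why: Oehlschlager–Brown (Z)-γ-chloroallylboration, in which the (Z)-γ-chloroallyl-BIpc2 reagent made in the flask adds through a chair Zimmerman–Traxler transition state to the Si face of 1 (ligands from (+)-α-pinene) to set C-3 (R) and C-4 (R) as the syn-chlorohydrin, whose alkoxide then closes the oxirane in the alkaline oxidative work-up by SN2 with inversion at C-4 to give the cis-epoxide.

**Step 2**
Reactants: 4 (2R,3S)-2-[2-(3,4-dimethoxyphenyl)ethyl]-3-ethenyloxirane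
Product: 6 (2R,3R)-3-[2-(3,4-dimethoxyphenyl)ethyl]oxirane-2-carbaldehyde (cis-epoxy aldehyde), via secondary ozonide 5 (not isolated)
Conditions: O3, CH2Cl2, −78 °C (Sudan Red 7B end-point); PPh3, −78 °C → rt
Reagents that add atoms: ozone, O=[O+][O-]
Why: ozonolysis with reductive work-up (Criegee mechanism) cleaves the terminal alkene far faster than ozone attacks the dimethoxyarene when dosed to the indicator end-point, and neither oxirane stereocentre is touched (the descriptor at the aldehyde-bearing carbon changes by ligand priority only).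

**Step 3**
Reactants: 6 (2R,3R)-3-[2-(3,4-dimethoxyphenyl)ethyl]oxirane-2-carbaldehyde; 7 tert-butyl(4-ethynylphenoxy)dimethylsilane
Product: 8 (1S)-3-[4-(tert-butyldimethylsilyloxy)phenyl]-1-{(2S,3R)-3-[2-(3,4-dimethoxyphenyl)ethyl]oxiran-2-yl}prop-2-yn-1-ol
Conditions: 7, n-BuLi, THF, −78 °C; then 6, −78 °C; AcOH quench
Reagents that add atoms: none
Why: 1,2-addition of a lithium acetylide to the aldehyde under Felkin–Anh (polar) control, the nucleophile entering anti to the oxirane C–O bond on the face left open by the cis substituent, gives the erythro (anti) carbinol, so C-5 is set S and the complete linear diarylheptanoid skeleton is in place.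

**Step 4 (key step)**
Reactants: 8 (1S)-3-[4-(tert-butyldimethylsilyloxy)phenyl]-1-{(2S,3R)-3-[2-(3,4-dimethoxyphenyl)ethyl]oxiran-2-yl}prop-2-yn-1-ol
Product: 9 (1S,2R)-1-{(1R)-3-[4-(tert-butyldimethylsilyloxy)phenyl]-1-hydroxyprop-2-yn-1-yl}-6,7-dimethoxy-1,2,3,4-tetrahydronaphthalen-2-ol
Conditions: BF3·OEt2 (1.2 equiv), CH2Cl2 (0.01 M), −78 → −30 °C
Reagents that add atoms: none
Why: biomimetic intramolecular epoxide–arene Friedel–Crafts alkylation in the 6-endo mode (5-exo closure at C-3 is geometrically disfavoured for an arene π-nucleophile), in which the ring A carbon para to a methoxy group attacks C-4 anti to the breaking C–O bond, so the cis-epoxide is converted with inversion at C-4 into the cis-1,2-tetralin (C-4 S) while C-3 and C-5 keep their configuration (the carbinol descriptor becomes R by priority only) and the alkyne, unlike a styrene, does not let C-5 ionise.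

**Step 5**
Reactants: 9 (1S,2R)-1-{(1R)-3-[4-(tert-butyldimethylsilyloxy)phenyl]-1-hydroxyprop-2-yn-1-yl}-6,7-dimethoxy-1,2,3,4-tetrahydronaphthalen-2-ol
Product: 11 (1S,2R)-1-[(1S,2E)-1-hydroxy-3-(4-hydroxyphenyl)prop-2-en-1-yl]-6,7-dimethoxy-1,2,3,4-tetrahydronaphthalen-2-ol (target), via silyl ether 10 (not isolated)
Conditions: NaAlH2(OCH2CH2OMe)2 (Red-Al), THF, 0 °C → rt; then MeOH, K2CO3, rt (same flask)
Reagents that add atoms: none
Why: alkoxide-directed trans-hydroalumination of the propargylic alcohol (Red-Al reduction) followed by protonolysis gives only the E-allylic alcohol, and the basic methanolic quench cleaves the aryl silyl ether, with no stereocentre touched (the carbinol descriptor returns to S).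

## Compound list

1 | 3-(3,4-dimethoxyphenyl)propanal | COc1ccc(CCC=O)cc1OC | starting material
2 | allyl chloride (3-chloroprop-1-ene) | C=CCCl | starting material
3 | (3R,4R)-4-chloro-1-(3,4-dimethoxyphenyl)hex-5-en-3-ol (syn-chlorohydrin, not isolated) | COc1ccc(CC[C@@H](O)[C@H](Cl)C=C)cc1OC | intermediate
4 | (2R,3S)-2-[2-(3,4-dimethoxyphenyl)ethyl]-3-ethenyloxirane (cis) | COc1ccc(CC[C@H]2O[C@H]2C=C)cc1OC | intermediate
5 | 3-{(2R,3R)-3-[2-(3,4-dimethoxyphenyl)ethyl]oxiran-2-yl}-1,2,4-trioxolane (secondary ozonide, both epimers at the trioxolane carbon, not isolated) | COc1ccc(CC[C@H]2O[C@H]2C3OCOO3)cc1OC | intermediate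
6 | (2R,3R)-3-[2-(3,4-dimethoxyphenyl)ethyl]oxirane-2-carbaldehyde (cis) | COc1ccc(CC[C@H]2O[C@H]2C=O)cc1OC | intermediate
7 | tert-butyl(4-ethynylphenoxy)dimethylsilane | C#Cc1ccc(O[Si](C)(C)C(C)(C)C)cc1 | starting material
8 | (1S)-3-[4-(tert-butyldimethylsilyloxy)phenyl]-1-{(2S,3R)-3-[2-(3,4-dimethoxyphenyl)ethyl]oxiran-2-yl}prop-2-yn-1-ol | COc1ccc(CC[C@H]2O[C@H]2[C@@H](O)C#Cc3ccc(O[Si](C)(C)C(C)(C)C)cc3)cc1OC | intermediate
9 | (1S,2R)-1-{(1R)-3-[4-(tert-butyldimethylsilyloxy)phenyl]-1-hydroxyprop-2-yn-1-yl}-6,7-dimethoxy-1,2,3,4-tetrahydronaphthalen-2-ol | COc1cc2c(cc1OC)[C@H]([C@@H](O)C#Cc1ccc(O[Si](C)(C)C(C)(C)C)cc1)[C@H](O)CC2 | intermediate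
10 | (1S,2R)-1-{(1S,2E)-3-[4-(tert-butyldimethylsilyloxy)phenyl]-1-hydroxyprop-2-en-1-yl}-6,7-dimethoxy-1,2,3,4-tetrahydronaphthalen-2-ol (not isolated) | COc1cc2c(cc1OC)[C@H]([C@@H](O)/C=C/c1ccc(O[Si](C)(C)C(C)(C)C)cc1)[C@H](O)CC2 | intermediate
11 | (1S,2R)-1-[(1S,2E)-1-hydroxy-3-(4-hydroxyphenyl)prop-2-en-1-yl]-6,7-dimethoxy-1,2,3,4-tetrahydronaphthalen-2-ol | COc1cc2c(cc1OC)[C@H]([C@@H](O)/C=C/c1ccc(O)cc1)[C@H](O)CC2 | target

## Step count and risks

Total steps: 5. Longest linear sequence: 5.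

**Step 4 (ring closure).** The attack at C-4 is slowed by the neighbouring carbinol. Competing paths are a Lewis-acid semipinacol shift of the alkynyl group or hydrogen from C-5 to C-4, Payne-type epoxide migration, and opening by fluoride. The fallback changes the order of events; it sets out from 4 and comes back at 9. The ring is closed on the vinyl epoxide 4 itself, where C-4 is allylic and the stereospecific 6-endo vinyloxirane–arene cyclisation is well behaved (BF3·OEt2, CH2Cl2, −78 °C), giving (1S,2R)-1-ethenyl-6,7-dimethoxy-1,2,3,4-tetrahydronaphthalen-2-ol F1. Ozonolysis (O3; PPh3) gives (1S,2R)-2-hydroxy-6,7-dimethoxy-1,2,3,4-tetrahydronaphthalene-1-carbaldehyde F2, used cold and at once. Addition of the Li acetylide of 7 (2.2 equiv, THF, −78 °C) gives the carbinol mixture (1S,2R)-1-{(1RS)-3-[4-(tert-butyldimethylsilyloxy)phenyl]-1-hydroxyprop-2-yn-1-yl}-6,7-dimethoxy-1,2,3,4-tetrahydronaphthalen-2-ol F3. MnO2 (CH2Cl2) oxidises only the propargylic alcohol to 3-[4-(tert-butyldimethylsilyloxy)phenyl]-1-[(1S,2R)-2-hydroxy-6,7-dimethoxy-1,2,3,4-tetrahydronaphthalen-1-yl]prop-2-yn-1-one F4. A Narasaka–Prasad reduction (Et2BOMe, NaBH4, THF–MeOH, −78 °C) then delivers the 1,3-syn diol 9, with C-5 now set from C-3.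

**Step 3 (acetylide addition).** The erythro:threo ratio may be modest and the cis-epoxy aldehyde is sensitive. The fallback sets the carbinol by a catalyst-controlled ketone reduction instead of a substrate-controlled addition; it sets out from 6 and comes back at 8. The unselective adduct (1RS)-3-[4-(tert-butyldimethylsilyloxy)phenyl]-1-{(2S,3R)-3-[2-(3,4-dimethoxyphenyl)ethyl]oxiran-2-yl}prop-2-yn-1-ol F5 is accepted and oxidised with MnO2 to 3-[4-(tert-butyldimethylsilyloxy)phenyl]-1-{(2R,3R)-3-[2-(3,4-dimethoxyphenyl)ethyl]oxiran-2-yl}prop-2-yn-1-one F6. Noyori transfer hydrogenation with RuCl(p-cymene)[(R,R)-TsDPEN] in i-PrOH then returns 8; alkynyl ketones are the best substrates for this catalyst, and this antipode places the alkynyl and oxiranyl groups as in 8.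

**Step 1 (chloroallylboration).** The −95 °C generation of the chloroallyl borane is technically demanding, and the ee or syn:anti ratio may fall short. The fallback takes the epoxide stereocentres from a Sharpless epoxidation and also avoids the ozonolysis of step 2; it sets out from 1 and comes back at 6. Still–Gennari olefination of 1 [(CF3CH2O)2P(O)CH2CO2Me, KN(SiMe3)2, 18-crown-6, THF, −78 °C] gives methyl (2Z)-5-(3,4-dimethoxyphenyl)pent-2-enoate F7. Reduction with i-Bu2AlH (CH2Cl2, −78 °C) gives (2Z)-5-(3,4-dimethoxyphenyl)pent-2-en-1-ol F8. Sharpless asymmetric epoxidation [Ti(OiPr)4, L-(+)-diethyl tartrate, t-BuOOH, 4 Å sieves, CH2Cl2, −20 °C] gives [(2S,3R)-3-[2-(3,4-dimethoxyphenyl)ethyl]oxiran-2-yl]methanol F9. Dess–Martin periodinane (NaHCO3, CH2Cl2) then gives 6.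

## Further compounds

F1 | step 4 | (1S,2R)-1-ethenyl-6,7-dimethoxy-1,2,3,4-tetrahydronaphthalen-2-ol | COc1cc2c(cc1OC)[C@H](C=C)[C@H](O)CC2
F2 | step 4 | (1S,2R)-2-hydroxy-6,7-dimethoxy-1,2,3,4-tetrahydronaphthalene-1-carbaldehyde | COc1cc2c(cc1OC)[C@H](C=O)[C@H](O)CC2
F3 | step 4 | (1S,2R)-1-{(1RS)-3-[4-(tert-butyldimethylsilyloxy)phenyl]-1-hydroxyprop-2-yn-1-yl}-6,7-dimethoxy-1,2,3,4-tetrahydronaphthalen-2-ol | COc1cc2c(cc1OC)[C@H](C(O)C#Cc1ccc(O[Si](C)(C)C(C)(C)C)cc1)[C@H](O)CC2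
F4 | step 4 | 3-[4-(tert-butyldimethylsilyloxy)phenyl]-1-[(1S,2R)-2-hydroxy-6,7-dimethoxy-1,2,3,4-tetrahydronaphthalen-1-yl]prop-2-yn-1-one | COc1cc2c(cc1OC)[C@H](C(=O)C#Cc1ccc(O[Si](C)(C)C(C)(C)C)cc1)[C@H](O)CC2
F5 | step 3 | (1RS)-3-[4-(tert-butyldimethylsilyloxy)phenyl]-1-{(2S,3R)-3-[2-(3,4-dimethoxyphenyl)ethyl]oxiran-2-yl}prop-2-yn-1-ol | COc1ccc(CC[C@H]2O[C@H]2C(O)C#Cc3ccc(O[Si](C)(C)C(C)(C)C)cc3)cc1OC
F6 | step 3 | 3-[4-(tert-butyldimethylsilyloxy)phenyl]-1-{(2R,3R)-3-[2-(3,4-dimethoxyphenyl)ethyl]oxiran-2-yl}prop-2-yn-1-one | COc1ccc(CC[C@H]2O[C@H]2C(=O)C#Cc3ccc(O[Si](C)(C)C(C)(C)C)cc3)cc1OC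
F7 | step 1 | methyl (2Z)-5-(3,4-dimethoxyphenyl)pent-2-enoate | COC(=O)/C=C\CCc1ccc(OC)c(OC)c1
F8 | step 1 | (2Z)-5-(3,4-dimethoxyphenyl)pent-2-en-1-ol | OC/C=C\CCc1ccc(OC)c(OC)c1
F9 | step 1 | [(2S,3R)-3-[2-(3,4-dimethoxyphenyl)ethyl]oxiran-2-yl]methanol | COc1ccc(CC[C@H]2O[C@H]2CO)cc1OC
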